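The numbers in the tables are simulated for substances that don't exist; scatter was added.

Start from the product: the left-handed and right-handed product building up in the autumn flask, the one asked about, and in the earlier summer run.

| flask | left-handed substrate | right-handed substrate | solid reagent | free catalyst | racemization catalyst | remark | time |
|---|---|---|---|---|---|---|---|
| autumn | 20 mM | 20 mM | 60 mM | 0.40 mM | 0.40 mM | the very flask that is asked about, followed so far |  |
| summer | 30 mM | 30 mM | 60 mM | 0.40 mM | 0.40 mM | run made earlier |  |
| flask | 20 mM | 20 mM | 60.0 mM | 0.40 mM | 0.40 mM |  | 30 h |

| run | time / h | left-handed product / % | right-handed product / % |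
|---|---|---|---|
| autumn | 0.500 | 1.0 | 3.3 |
| autumn | 0.833 | 0.1 | 0 |
| autumn | 1.33 | 3.0 | 0 |
| autumn | 2.00 | 0.3 | 0 |
| autumn | 4.00 | 3.6 | 2.0 |
| autumn | 6.00 | 5.0 | 1.5 |
| summer | 2.50 | 1.1 | 1.1 |
| summer | 4.00 | 0.4 | 0.9 |
| summer | 6.00 | 4.8 | 3.6 |
| summer | 10.0 | 7.6 | 3.4 |
| summer | 20.0 | 17.0 | 5.5 |
| summer | 30.0 | 25.5 | 10.6 |

(standard deviation of a reading: 1 percentage point)

- free catalyst is single-handed; left-handed substrate and right-handed substrate are mirror images of each other, charged as a racemate, each of them at the stated concentration
- as a solid, counted per litre of solution: solid reagent
- the earlier runs were read with a standard deviation of 1 percentage point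
- at the start none of the solid reagent is in solution
- an excess is below zero if the other one leads

1. left-handed product and right-handed product together, in percent of the left-handed substrate and right-handed substrate charged together, at 30 h
2. excess of left-handed product over right-handed product in the product at 30 h
3. whether the exchange between left-handed substrate and right-handed substrate keeps pace with the reaction: how far the product's excess at 30 h gets from its value without exchange to its value with instant exchange (above 80% keeps pace, below 20% hardly takes part, else lags behind)

Take the plain ratio of the two products first. In the summer run at 30.0 h it reads 2.41. This equals the selectivity factor s, the left-handed substrate's rate over the right-handed one's at equal concentration, provided exchange holds the two substrates equal.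

Now follow one molecule. Suppose each hand reacts in proportion to what is left of it, the left-handed s times as fast over the same stretch of time; then, if neither changes hand, a left-handed molecule's chance of surviving equals a right-handed one's raised to s. Call L and D the parts of left-handed and right-handed substrate left, each of its own charge; the survival exponent s = ln L / ln D then follows from the products. The summer run at 30.0 h gives L = 49.0% and D = 78.8%, so s = 2.99, more than the plain ratio.

The two ways part, so test them. Up to 20.0 h the summer products read a ratio of 3.09, but what forms afterwards reads 1.67. Equal substrates keep that ratio steady, while the survival rule lets it sink towards s·L/D = 1.86. With 1 percentage point on each reading this is a leaning, not proof, yet I take the survival rule: exchange hardly takes part.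

For the autumn flask, my reckoning takes over the summer percentages, with the two products together reading 6.50% in the autumn run against 8.40% in the summer run at 6.00 h. That gives 36.1% at 30 h and an excess of 41.3%, against 49.9% reckoned from this s for instant exchange.

The forecast gives 38%, 43% and keeps pace, above my figures and against me on the pace: “This weakly favours exchange keeping pace”.

The flask gives 43.4%, an excess of 44.0%, and exchange hardly takes part, at 5.2% of the way.

    coupling partner + free catalyst + right-handed substrate → free catalyst + right-handed product (k = 8990 L² mol⁻² h⁻¹)
    solid reagent ⇌ coupling partner, rate k2*(cs2 - [coupling partner]) while solid is left; crystals form when [coupling partner] > cs2 (solubility = 14.0 mM, k = 0.0616 h⁻¹)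
    left-handed substrate + racemization catalyst ⇌ right-handed substrate + racemization catalyst, rate k3*[racemization catalyst]*[left-handed substrate] forward; the back reaction follows from the equilibrium constant (k = 92.4 L mol⁻¹ h⁻¹)
    2 racemization catalyst → spent catalyst (k = 1040 L mol⁻¹ h⁻¹)
    coupling partner + free catalyst + left-handed substrate → free catalyst + left-handed product (k = 31000 L² mol⁻² h⁻¹)
    racemization catalyst ⇌ dormant form (K = 2.72, k = 0.0219 h⁻¹)

The conversion of the autumn flask stands above my 36.1%. Carry over the s read from the summer run: the autumn flask keeps 74% of its right-handed substrate at 30 h, which raised to s gives 41.4%, and 39% of the left-handed stands there. Now take the neighbour with 1.6 mM of free catalyst, its other charges and its time as in the autumn flask. It reaches 56.0% with an excess of 38.8% and keeps 64% of its right-handed substrate. Raised to s, that gives 26.3%, and the neighbour holds 24% of its left-handed substrate.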